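**Plan**

1. Target as read from the SMILES: gallocatechin-(4α→8)-catechin-(4α→8)-catechin. Every unit is (2R,3S) and the interflavan carbons are (4S) in the top unit and (4R) in the middle unit, so both upper pyran rings are 2,3-trans-3,4-trans.
2. Cuts: (i) the 14 O–benzyl bonds; (ii) in each upper pyran ring the C3–O and C4–H bonds together, back to a C3=C4 alkene; (iii) the two C4(sp2)–C8(aryl) bonds, each as a Negishi coupling of a flav-3-en-4-yl triflate with a C8 arylzinc.
3. Enabling feature: in the pyran rings of the top (gallocatechin) and middle (catechin) units, O-3 and H-4 are cis and both lie on the face opposite the C2 aryl, and C4 is the fully substituted carbon. This is the signature of a syn H–B addition to a 4-aryl-flav-3-ene anti to its C2 aryl.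
4. Forward: the bottom unit is 8-bromo-penta-O-benzylcatechin from (+)-catechin. The middle and top units are (2S)-flavanone enol triflates whose pyran rings are closed in chromone syntheses. Coupling bottom→middle→top gives a flat bis(4-aryl-2H-chromene), then one double hydroboration–oxidation and hydrogenolysis follow.
5. Stereochemistry: C2/C3 of the bottom unit come from the chiral pool; C2 of the middle and top units from Rh-catalysed asymmetric 1,4-arylation; C3 and C4 of both upper units (4 of 8 centres) are relayed from C2 in the key step. The 4→8 regiochemistry and the chain length are fixed by the positions of Br and OTf.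

Key step: step 13

Assumption: 5, 9 and 14 are taken as catalogue compounds (5 is otherwise one O-benzylation from 2,4,6-trihydroxyacetophenone, 14 one borylation from 5-bromo-1,2,3-tris(benzyloxy)benzene).

**Route**

Step 1
Reactants: 1 (+)-catechin
Product: 2 5,7,3',4'-tetra-O-benzyl-(+)-catechin
Conditions: BnBr (4.4 equiv), K2CO3, DMF, 0 °C→rt, Ar
Reagents that add atoms: benzyl bromide, BrCc1ccccc1
Why: Williamson etherification with carbonate should alkylate only the four phenols, leaving the secondary 3-OH free and the chiral-pool (2R,3S) centres untouched.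

Step 2
Reactants: 2 5,7,3',4'-tetra-O-benzyl-(+)-catechin
Product: 3 8-bromo-5,7,3',4'-tetra-O-benzyl-(+)-catechin
Conditions: NBS (1.0 equiv), CH2Cl2, −78 °C→rt
Reagents that add atoms: N-bromosuccinimide, O=C1CCC(=O)N1Br
Why: Electrophilic aromatic bromination of 5,7-dialkoxyflavans is established to occur at C8, the most nucleophilic A-ring position, and one equivalent at low temperature should avoid 6,8-dibromination.

Step 3
Reactants: 3 8-bromo-5,7,3',4'-tetra-O-benzyl-(+)-catechin
Product: 4 8-bromo-3,5,7,3',4'-penta-O-benzyl-(+)-catechin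
Conditions: NaH, BnBr, DMF, 0 °C→rt
Reagents that add atoms: benzyl bromide, BrCc1ccccc1
Why: Williamson etherification of the 3-alkoxide removes the only acidic proton before halogen–lithium exchange and affects no stereocentre.

Step 4
Reactants: 5 1-[2-hydroxy-4,6-bis(benzyloxy)phenyl]ethanone
Product: 6 1-[3-bromo-2-hydroxy-4,6-bis(benzyloxy)phenyl]ethanone
Conditions: NBS (1.0 equiv), i-Pr2NH (10 mol%), CH2Cl2, 0 °C
Reagents that add atoms: N-bromosuccinimide, O=C1CCC(=O)N1Br
Why: Amine-catalysed NBS bromination of phenols is ortho-selective, so bromine should enter C3 (between OH and 4-OBn), the carbon that becomes C8 of the middle unit; the regiochemistry is to be confirmed by NOE of the remaining aryl H to both OCH2Ph groups.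

Step 5
Reactants: 6 1-[3-bromo-2-hydroxy-4,6-bis(benzyloxy)phenyl]ethanone
Product: 8 8-bromo-5,7-bis(benzyloxy)-4H-chromen-4-one, via enaminone 7 (not isolated)
Conditions: DMF-DMA, toluene, 100 °C; then conc. HCl, CH2Cl2, rt
Reagents that add atoms: N,N-dimethylformamide dimethyl acetal, COC(OC)N(C)C
Why: The standard enaminone chromone synthesis applies: condensation of the methyl ketone with the amide acetal, then acid-induced 6-endo oxa-Michael addition of the phenol and loss of dimethylamine closes the γ-pyrone ring.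

Step 6
Reactants: 8 8-bromo-5,7-bis(benzyloxy)-4H-chromen-4-one; 9 [3,4-bis(benzyloxy)phenyl]boronic acid
Product: 10 (2S)-8-bromo-5,7-bis(benzyloxy)-2-[3,4-bis(benzyloxy)phenyl]chroman-4-one
Conditions: [Rh(OH)(cod)]2 (2.5 mol%), electron-poor atropisomeric bisphosphine of the MeO-F12-BIPHEP class (5.5 mol%, antipode giving 2S), 9 (3 equiv), toluene/H2O, 30 °C
Reagents that add atoms: none
Why: Hayashi–Miyaura-type Rh(I)-catalysed asymmetric 1,4-addition of an arylboronic acid to a chromone sets C2 under catalyst control (2S in the flavanone is spatially the 2R arrangement of flavan-3-ols); the base-free medium should suppress retro-oxa-Michael racemisation, and the hindered electron-rich C–Br bond is inert to Rh(I).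

Step 7
Reactants: 10 (2S)-8-bromo-5,7-bis(benzyloxy)-2-[3,4-bis(benzyloxy)phenyl]chroman-4-one
Product: 11 (2S)-8-bromo-5,7-bis(benzyloxy)-2-[3,4-bis(benzyloxy)phenyl]-2H-chromen-4-yl trifluoromethanesulfonate
Conditions: PhNTf2 (1.2 equiv), KHMDS (1.15 equiv, added last), THF, −78 °C
Reagents that add atoms: N-phenylbis(trifluoromethanesulfonimide), O=S(=O)(N(c1ccccc1)S(=O)(=O)C(F)(F)F)C(F)(F)F
Why: Kinetic deprotonation at C3 (the only enolisable position) with in-situ O-sulfonylation should trap the enolate as the enol triflate before E1cB ring opening to the chalcone can erode C2.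

Step 8
Reactants: 5 1-[2-hydroxy-4,6-bis(benzyloxy)phenyl]ethanone
Product: 13 5,7-bis(benzyloxy)-4H-chromen-4-one, via enaminone 12 (not isolated)
Conditions: DMF-DMA, toluene, 100 °C; then conc. HCl, CH2Cl2, rt
Reagents that add atoms: N,N-dimethylformamide dimethyl acetal, COC(OC)N(C)C
Why: Same enaminone chromone synthesis as in step 5 (amide-acetal condensation, then 6-endo oxa-Michael addition and loss of dimethylamine).

Step 9
Reactants: 13 5,7-bis(benzyloxy)-4H-chromen-4-one; 14 [3,4,5-tris(benzyloxy)phenyl]boronic acid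
Product: 15 (2S)-5,7-bis(benzyloxy)-2-[3,4,5-tris(benzyloxy)phenyl]chroman-4-one
Conditions: [Rh(OH)(cod)]2 (2.5 mol%), same bisphosphine antipode as in step 6 (5.5 mol%), 14 (3 equiv), toluene/H2O, 30 °C
Reagents that add atoms: none
Why: The same Rh(I)-catalysed asymmetric 1,4-arylation of a chromone as in step 6 should set C2 of the top unit (2S) under catalyst control.

Step 10
Reactants: 15 (2S)-5,7-bis(benzyloxy)-2-[3,4,5-tris(benzyloxy)phenyl]chroman-4-one
Product: 16 (2S)-5,7-bis(benzyloxy)-2-[3,4,5-tris(benzyloxy)phenyl]-2H-chromen-4-yl trifluoromethanesulfonate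
Conditions: PhNTf2 (1.2 equiv), KHMDS (1.15 equiv, added last), THF, −78 °C
Reagents that add atoms: N-phenylbis(trifluoromethanesulfonimide), O=S(=O)(N(c1ccccc1)S(=O)(=O)C(F)(F)F)C(F)(F)F
Why: Kinetic enolate O-triflation as in step 7, with in-situ trapping to keep C2 intact.

Step 11
Reactants: 4 8-bromo-3,5,7,3',4'-penta-O-benzyl-(+)-catechin; 11 (2S)-8-bromo-5,7-bis(benzyloxy)-2-[3,4-bis(benzyloxy)phenyl]-2H-chromen-4-yl trifluoromethanesulfonate
Product: 19 (2S)-8-bromo-5,7-bis(benzyloxy)-2-[3,4-bis(benzyloxy)phenyl]-4-(3,5,7,3',4'-penta-O-benzylcatechin-8-yl)-2H-chromene, via aryllithium 17 (not isolated), via arylzinc chloride 18 (not isolated)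
Conditions: 4 (1.2 equiv), t-BuLi (2.4 equiv), THF, −78 °C; ZnCl2 (1.3 equiv), −78 °C→rt; then 11 (1.0 equiv), Pd(PPh3)4 (5 mol%), THF, 55 °C, dark
Reagents that add atoms: none
Why: Br/Li exchange, transmetalation to zinc and Negishi coupling should join C8 of the bottom unit to C4 of the middle unit regiospecifically, since 2,6-dialkoxyarylzinc reagents couple with cyclic enol triflates and the vinyl C–OTf bond undergoes oxidative addition much faster than the di-ortho-substituted, electron-rich C8–Br bond kept for step 12; no stereocentre is formed.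

Step 12
Reactants: 19 (2S)-8-bromo-5,7-bis(benzyloxy)-2-[3,4-bis(benzyloxy)phenyl]-4-(3,5,7,3',4'-penta-O-benzylcatechin-8-yl)-2H-chromene; 16 (2S)-5,7-bis(benzyloxy)-2-[3,4,5-tris(benzyloxy)phenyl]-2H-chromen-4-yl trifluoromethanesulfonate
Product: 22 tetradeca-O-benzyl bis(flav-3-ene) trimer [top (2S)-flav-3-ene C4 bonded to C8 of the middle (2S)-flav-3-ene whose C4 is bonded to C8 of penta-O-benzylcatechin], via aryllithium 20 (not isolated), via arylzinc chloride 21 (not isolated)
Conditions: 19 (1.0 equiv), t-BuLi (2.1 equiv), THF, −78 °C; ZnCl2 (1.2 equiv), −78 °C→rt; then 16 (1.3 equiv), Pd2(dba)3 (2.5 mol%), SPhos (10 mol%), THF, 60 °C, dark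
Reagents that add atoms: none
Why: The same Negishi sequence places the metal at C8 of the middle unit so that only the C4(top)–C8(middle) bond can form; as no other C–halogen bond remains, a bulky biarylphosphine catalyst suited to the hindered coupling can be used, and exchange at −78 °C should outrun any reaction of t-BuLi with the styrene-type alkene.

Step 13
Reactants: 22 tetradeca-O-benzyl bis(flav-3-ene) trimer
Product: 24 tetradeca-O-benzyl gallocatechin-(4α→8)-catechin-(4α→8)-catechin (3-OH free on the top/middle units; top 2R,3S,4S; middle 2R,3S,4R; bottom 2R,3S), via bis-alkylborane 23 (not isolated)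
Conditions: BH3·THF (8 equiv), THF, 0 °C→rt, dark, Ar; then 3 M NaOH, 30% H2O2, 0 °C→rt
Reagents that add atoms: hydrogen peroxide, OO
Why: Concerted four-centre syn addition of H–B across each C3=C4 bond (boron to C3, the only CH terminus of a trisubstituted alkene whose C4 carries two electron-rich aryl groups; hydride to C4), followed by stereoretentive alkaline-peroxide C–B→C–O oxidation, is the classical hydroboration–oxidation of flav-3-enes to 2,3-trans-flavan-3-ols, here run on two rings at once. No ring is closed: the two flat 2H-pyran rings already present become the two saturated, all-equatorial pyran rings of the upper units. C3 of each ring should be set by attack of borane on the face anti to the adjacent C2 aryl (1,2-induction from the catalyst-derived C2 centre), and C4 is set by the syn mechanism, which puts H-4 on the same face as O-3 and so the flavanyl substituent trans to the 3-OH (4α). The two rings react independently under local control, so no induction between units is needed, and any slowly interconverting rotamers about the two C4–C8 axes of 22 converge because each axis becomes an sp3–sp2 bond. The step needs regioselectivity (B at C3, secured by the substitution pattern and by the donor A-ring, which favours hydride transfer to C4) and facial selectivity (secured by the C2 aryl next to the carbon that takes boron); benzyl ethers and the saturated bottom unit are inert to BH3 and NaOH/H2O2.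

Step 14
Reactants: 24 tetradeca-O-benzyl gallocatechin-(4α→8)-catechin-(4α→8)-catechin
Product: 25 gallocatechin-(4α→8)-catechin-(4α→8)-catechin (CNP0155646.1)
Conditions: H2 (1 atm), 20% Pd(OH)2/C, THF/MeOH/H2O, rt; filtration, Sephadex LH-20, lyophilisation
Reagents that add atoms: none
Why: Neutral hydrogenolysis over Pearlman's catalyst should cleave all fourteen benzyl ethers while leaving the interflavan C4–C8 bonds and the eight stereocentres untouched, as is usual for benzylated proanthocyanidin oligomers.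

**Compound list**

1 | (+)-catechin, (2R,3S) | Oc1cc(O)c2c(c1)O[C@H](c1ccc(O)c(O)c1)[C@@H](O)C2 | starting material
2 | 5,7,3',4'-tetra-O-benzyl-(+)-catechin, (2R,3S) | c1c(OCc3ccccc3)cc(OCc3ccccc3)c2c1O[C@H](c1ccc(OCc3ccccc3)c(OCc3ccccc3)c1)[C@@H](O)C2 | intermediate
3 | 8-bromo-5,7,3',4'-tetra-O-benzyl-(+)-catechin | Brc1c(OCc3ccccc3)cc(OCc3ccccc3)c2c1O[C@H](c1ccc(OCc3ccccc3)c(OCc3ccccc3)c1)[C@@H](O)C2 | intermediate
4 | 8-bromo-3,5,7,3',4'-penta-O-benzyl-(+)-catechin | Brc1c(OCc3ccccc3)cc(OCc3ccccc3)c2c1O[C@H](c1ccc(OCc3ccccc3)c(OCc3ccccc3)c1)[C@@H](OCc3ccccc3)C2 | intermediate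
5 | 1-[2-hydroxy-4,6-bis(benzyloxy)phenyl]ethanone | CC(=O)c1c(O)cc(OCc2ccccc2)cc1OCc1ccccc1 | starting material
6 | 1-[3-bromo-2-hydroxy-4,6-bis(benzyloxy)phenyl]ethanone | CC(=O)c1c(O)c(Br)c(OCc2ccccc2)cc1OCc1ccccc1 | intermediate
7 | (E)-1-[3-bromo-2-hydroxy-4,6-bis(benzyloxy)phenyl]-3-(dimethylamino)prop-2-en-1-one | CN(C)/C=C/C(=O)c1c(O)c(Br)c(OCc2ccccc2)cc1OCc1ccccc1 | intermediate
8 | 8-bromo-5,7-bis(benzyloxy)-4H-chromen-4-one | O=c1ccoc2c(Br)c(OCc3ccccc3)cc(OCc3ccccc3)c12 | intermediate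
9 | [3,4-bis(benzyloxy)phenyl]boronic acid | OB(O)c1ccc(OCc2ccccc2)c(OCc2ccccc2)c1 | starting material
10 | (2S)-8-bromo-5,7-bis(benzyloxy)-2-[3,4-bis(benzyloxy)phenyl]chroman-4-one | Brc1c(OCc3ccccc3)cc(OCc3ccccc3)c2c1O[C@H](c1ccc(OCc3ccccc3)c(OCc3ccccc3)c1)CC2=O | intermediate
11 | (2S)-8-bromo-5,7-bis(benzyloxy)-2-[3,4-bis(benzyloxy)phenyl]-2H-chromen-4-yl triflate | Brc1c(OCc3ccccc3)cc(OCc3ccccc3)c2c1O[C@H](c1ccc(OCc3ccccc3)c(OCc3ccccc3)c1)C=C2OS(=O)(=O)C(F)(F)F | intermediate
12 | (E)-1-[2-hydroxy-4,6-bis(benzyloxy)phenyl]-3-(dimethylamino)prop-2-en-1-one | CN(C)/C=C/C(=O)c1c(O)cc(OCc2ccccc2)cc1OCc1ccccc1 | intermediate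
13 | 5,7-bis(benzyloxy)-4H-chromen-4-one | O=c1ccoc2cc(OCc3ccccc3)cc(OCc3ccccc3)c12 | intermediate
14 | [3,4,5-tris(benzyloxy)phenyl]boronic acid | OB(O)c1cc(OCc2ccccc2)c(OCc2ccccc2)c(OCc2ccccc2)c1 | starting material
15 | (2S)-5,7-bis(benzyloxy)-2-[3,4,5-tris(benzyloxy)phenyl]chroman-4-one | c1c(OCc3ccccc3)cc(OCc3ccccc3)c2c1O[C@H](c1cc(OCc3ccccc3)c(OCc3ccccc3)c(OCc3ccccc3)c1)CC2=O | intermediate
16 | (2S)-5,7-bis(benzyloxy)-2-[3,4,5-tris(benzyloxy)phenyl]-2H-chromen-4-yl triflate | c1c(OCc3ccccc3)cc(OCc3ccccc3)c2c1O[C@H](c1cc(OCc3ccccc3)c(OCc3ccccc3)c(OCc3ccccc3)c1)C=C2OS(=O)(=O)C(F)(F)F | intermediate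
17 | 8-lithio-3,5,7,3',4'-penta-O-benzylcatechin | [Li]c1c(OCc3ccccc3)cc(OCc3ccccc3)c2c1O[C@H](c1ccc(OCc3ccccc3)c(OCc3ccccc3)c1)[C@@H](OCc3ccccc3)C2 | intermediate
18 | (3,5,7,3',4'-penta-O-benzylcatechin-8-yl)zinc chloride | Cl[Zn]c1c(OCc3ccccc3)cc(OCc3ccccc3)c2c1O[C@H](c1ccc(OCc3ccccc3)c(OCc3ccccc3)c1)[C@@H](OCc3ccccc3)C2 | intermediate
19 | (2S)-8-bromo-5,7-bis(benzyloxy)-2-[3,4-bis(benzyloxy)phenyl]-4-(penta-O-benzylcatechin-8-yl)-2H-chromene | Brc1c(OCc3ccccc3)cc(OCc3ccccc3)c2c1O[C@H](c1ccc(OCc3ccccc3)c(OCc3ccccc3)c1)C=C2c1c(OCc3ccccc3)cc(OCc3ccccc3)c2c1O[C@H](c1ccc(OCc3ccccc3)c(OCc3ccccc3)c1)[C@@H](OCc3ccccc3)C2 | intermediate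
20 | 8-lithio derivative of 19 (Li in place of Br) | [Li]c1c(OCc3ccccc3)cc(OCc3ccccc3)c2c1O[C@H](c1ccc(OCc3ccccc3)c(OCc3ccccc3)c1)C=C2c1c(OCc3ccccc3)cc(OCc3ccccc3)c2c1O[C@H](c1ccc(OCc3ccccc3)c(OCc3ccccc3)c1)[C@@H](OCc3ccccc3)C2 | intermediate
21 | 8-(chlorozincio) derivative of 19 (ZnCl in place of Br) | Cl[Zn]c1c(OCc3ccccc3)cc(OCc3ccccc3)c2c1O[C@H](c1ccc(OCc3ccccc3)c(OCc3ccccc3)c1)C=C2c1c(OCc3ccccc3)cc(OCc3ccccc3)c2c1O[C@H](c1ccc(OCc3ccccc3)c(OCc3ccccc3)c1)[C@@H](OCc3ccccc3)C2 | intermediate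
22 | tetradeca-O-benzyl bis(flav-3-ene) trimer, both chromene C2 (S), bottom unit (2R,3S) | c1c(OCc3ccccc3)cc(OCc3ccccc3)c2c1O[C@H](c1cc(OCc3ccccc3)c(OCc3ccccc3)c(OCc3ccccc3)c1)C=C2c1c(OCc3ccccc3)cc(OCc3ccccc3)c2c1O[C@H](c1ccc(OCc3ccccc3)c(OCc3ccccc3)c1)C=C2c1c(OCc3ccccc3)cc(OCc3ccccc3)c2c1O[C@H](c1ccc(OCc3ccccc3)c(OCc3ccccc3)c1)[C@@H](OCc3ccccc3)C2 | intermediate
23 | bis(alkylborane): BH2 at C3 of the top and middle units, cis to H-4 and trans to the C2 aryl | c1c(OCc3ccccc3)cc(OCc3ccccc3)c2c1O[C@H](c1cc(OCc3ccccc3)c(OCc3ccccc3)c(OCc3ccccc3)c1)[C@@H](B)[C@@H]2c1c(OCc3ccccc3)cc(OCc3ccccc3)c2c1O[C@H](c1ccc(OCc3ccccc3)c(OCc3ccccc3)c1)[C@@H](B)[C@@H]2c1c(OCc3ccccc3)cc(OCc3ccccc3)c2c1O[C@H](c1ccc(OCc3ccccc3)c(OCc3ccccc3)c1)[C@@H](OCc3ccccc3)C2 | intermediate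
24 | tetradeca-O-benzyl gallocatechin-(4α→8)-catechin-(4α→8)-catechin, 3-OH free on top and middle units | c1c(OCc3ccccc3)cc(OCc3ccccc3)c2c1O[C@H](c1cc(OCc3ccccc3)c(OCc3ccccc3)c(OCc3ccccc3)c1)[C@@H](O)[C@@H]2c1c(OCc3ccccc3)cc(OCc3ccccc3)c2c1O[C@H](c1ccc(OCc3ccccc3)c(OCc3ccccc3)c1)[C@@H](O)[C@@H]2c1c(OCc3ccccc3)cc(OCc3ccccc3)c2c1O[C@H](c1ccc(OCc3ccccc3)c(OCc3ccccc3)c1)[C@@H](OCc3ccccc3)C2 | intermediate
25 | gallocatechin-(4α→8)-catechin-(4α→8)-catechin (CNP0155646.1) | Oc1cc(O)c2c(c1)O[C@H](c1cc(O)c(O)c(O)c1)[C@@H](O)[C@@H]2c1c(O)cc(O)c2c1O[C@H](c1ccc(O)c(O)c1)[C@@H](O)[C@@H]2c1c(O)cc(O)c2c1O[C@H](c1ccc(O)c(O)c1)[C@@H](O)C2 | target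

**Step count and risks**

Total step count: 14. Longest linear sequence: 8 steps (5 → 6 → 8 → 10 → 11 → 19 → 22 → 24 → 25; steps 4, 5, 6, 7, 11, 12, 13, 14).

Steps most likely to fail:

1. Step 13. Facial selectivity of borane attack may be insufficient in one of the two rings (the perpendicular C4 aryl competing with the C2 aryl for control), or hydroboration of the hindered alkenes may stop at the mono-adduct. Fallback: abandon the alkene route and make both interflavan bonds by Lewis-acid-promoted flavan-4-yl cation arylation, which is known to give mainly 3,4-trans products in the catechin series. It sets out from 2 and rejoins the route at 24. Benzylation of 2 (NaH, BnBr) gives 3,5,7,3',4'-penta-O-benzylcatechin F1. Separately, 2 is oxidised at C4 with DDQ in the presence of 2-ethoxyethanol to 4-(2-ethoxyethoxy)-tetra-O-benzylcatechin F2. F2 with excess F1 and catalytic TMSOTf in CH2Cl2 at −78 °C should give the nona-O-benzyl catechin-(4α→8)-catechin dimer F3. Purchased (+)-gallocatechin is benzylated (BnBr, K2CO3) to 5,7,3',4',5'-penta-O-benzylgallocatechin F4 and oxidised in the same way to its 4-(2-ethoxyethoxy) derivative F5. F5 is then coupled with excess F3 (TMSOTf) at C8 of the upper unit to give 24, which enters step 14.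

2. Step 11. Transmetalation and reductive elimination at the doubly ortho-substituted aryl may be slow, leading to protodemetalation of 18, or oxidative addition at the C8–Br bond may compete and cause oligomerisation. Fallback: replace the cross-coupling by carbonyl addition and dehydration. It sets out from 4 and 10 and rejoins at 19. Aryllithium 17 (from 4, t-BuLi) is transmetalated with anhydrous CeCl3 and added to ketone 10 at −78 °C to give the tertiary 4-aryl-flavan-4-ol F6 (either C4 epimer). Acid-catalysed dehydration (PPTS, toluene) through the doubly benzylic C4 cation with loss of H-3 should give 19.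

3. Step 6. The electron-rich, ortho-brominated chromone may react sluggishly, and the catalyst may give incomplete enantiocontrol or over-addition to the product ketone. Fallback: racemic synthesis and resolution, setting out from 6 and rejoining at 10. Claisen–Schmidt condensation of 6 with purchased 3,4-bis(benzyloxy)benzaldehyde (KOH, EtOH) gives the 2'-hydroxychalcone F7. Oxa-Michael cyclisation (NaOAc, EtOH, reflux) gives the racemic flavanone F8. Preparative HPLC on a chiral stationary phase then delivers the (2S)-enantiomer 10.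

**Further compounds**

F1 | step 13 | 3,5,7,3',4'-penta-O-benzyl-(+)-catechin | c1c(OCc3ccccc3)cc(OCc3ccccc3)c2c1O[C@H](c1ccc(OCc3ccccc3)c(OCc3ccccc3)c1)[C@@H](OCc3ccccc3)C2
F2 | step 13 | 4-(2-ethoxyethoxy)-5,7,3',4'-tetra-O-benzylcatechin (C4 configuration immaterial) | c1c(OCc3ccccc3)cc(OCc3ccccc3)c2c1O[C@H](c1ccc(OCc3ccccc3)c(OCc3ccccc3)c1)[C@@H](O)C2OCCOCC
F3 | step 13 | nona-O-benzyl catechin-(4α→8)-catechin, 3-OH free on the upper unit | c1c(OCc3ccccc3)cc(OCc3ccccc3)c2c1O[C@H](c1ccc(OCc3ccccc3)c(OCc3ccccc3)c1)[C@@H](O)[C@@H]2c1c(OCc3ccccc3)cc(OCc3ccccc3)c2c1O[C@H](c1ccc(OCc3ccccc3)c(OCc3ccccc3)c1)[C@@H](OCc3ccccc3)C2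
F4 | step 13 | 5,7,3',4',5'-penta-O-benzyl-(+)-gallocatechin | c1c(OCc3ccccc3)cc(OCc3ccccc3)c2c1O[C@H](c1cc(OCc3ccccc3)c(OCc3ccccc3)c(OCc3ccccc3)c1)[C@@H](O)C2
F5 | step 13 | 4-(2-ethoxyethoxy)-5,7,3',4',5'-penta-O-benzylgallocatechin (C4 configuration immaterial) | c1c(OCc3ccccc3)cc(OCc3ccccc3)c2c1O[C@H](c1cc(OCc3ccccc3)c(OCc3ccccc3)c(OCc3ccccc3)c1)[C@@H](O)C2OCCOCC
F6 | step 11 | (2S)-8-bromo-5,7-bis(benzyloxy)-2-[3,4-bis(benzyloxy)phenyl]-4-(penta-O-benzylcatechin-8-yl)chroman-4-ol (C4 epimers) | Brc1c(OCc3ccccc3)cc(OCc3ccccc3)c2c1O[C@H](c1ccc(OCc3ccccc3)c(OCc3ccccc3)c1)CC2(O)c1c(OCc3ccccc3)cc(OCc3ccccc3)c2c1O[C@H](c1ccc(OCc3ccccc3)c(OCc3ccccc3)c1)[C@@H](OCc3ccccc3)C2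
F7 | step 6 | (E)-1-[3-bromo-2-hydroxy-4,6-bis(benzyloxy)phenyl]-3-[3,4-bis(benzyloxy)phenyl]prop-2-en-1-one | O=C(/C=C/c1ccc(OCc2ccccc2)c(OCc2ccccc2)c1)c1c(O)c(Br)c(OCc2ccccc2)cc1OCc1ccccc1
F8 | step 6 | racemic 8-bromo-5,7-bis(benzyloxy)-2-[3,4-bis(benzyloxy)phenyl]chroman-4-one | Brc1c(OCc3ccccc3)cc(OCc3ccccc3)c2c1OC(c1ccc(OCc3ccccc3)c(OCc3ccccc3)c1)CC2=O
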